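X is the product we follow here, and at 120 s south-east holds 42.3% of it and east 30.9%, from the same G charge. The two runs differ in J.

| flask | G | J | remark | time |
|---|---|---|---|---|
| south-east | 2.9 M | 0.43 M | run made earlier |  |
| east | 2.9 M | 1.2 M | run made earlier |  |
| beta | 2.9 M | 1.40 M |  | 2.0 min |
| alpha | 2.9 M | 0.580 M |  | 2.0 min |

| run | time / s | E / % | G / % | X / % | D / % |
|---|---|---|---|---|---|
| south-east | 10.0 | 10.4 | 64.2 | 1.9 | 9.6 |
| south-east | 30.0 | 19.7 | 40.7 | 9.4 | 14.6 |
| south-east | 60.0 | 24.0 | 22.3 | 22.4 | 16.2 |
| south-east | 80.0 | 25.6 | 15.9 | 30.0 | 12.8 |
| south-east | 120 | 26.7 | 8.9 | 42.3 | 7.6 |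
| east | 10.0 | 6.2 | 45.0 | 1.8 | 5.9 |
| east | 20.0 | 8.9 | 36.8 | 3.5 | 9.7 |
| east | 30.0 | 10.8 | 29.2 | 6.1 | 12.1 |
| east | 60.0 | 13.2 | 17.2 | 17.1 | 11.6 |
| east | 120 | 14.3 | 6.5 | 30.9 | 6.3 |

(readings scatter by 0.5 percentage points)

- a species is counted by the G in it: one E counts as two

* which of these there is most of at the end, counted by the G in it, beta (E / D / G / X)
* which of these there is most of at the end, counted by the G in it, alpha (E / D / G / X)
* amount of the one of these that there is most of at the end, in percent of the G charged, beta
* amount of the one of these that there is most of at the end, in percent of the G charged, alpha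

1. We add the four readings of each run. South-east gives 86.1% at 10.0 s and 85.5% at 120 s. East gives 58.9% and 58.0%. The shortfall is there at the first reading and does not come back.

2. We write the balance of J, charged in the smaller amount and so the limiting reagent of this loss. The free share of alpha, the part of the G charge left once each J has taken one G, is 80.0%. The same sum gives south-east 85.2%, east 58.6% and beta 51.7%, and the two simulated values match the totals above.

3. East looks like beta, and the time is the same. X is 52.7% of the free share in east and 49.7% in south-east, so that fraction shifts far less than the free share does. Beta must therefore end below east in X, because its free share is smaller.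

4. Our reckoning carries each neighbour's fraction over. Beta gets 27.3% of X from east, and alpha gets 39.7% from south-east. E, carried the same way, gives 12.6% for beta and 25.1% for alpha, so we say X in both flasks.

5. The forecast says X for beta and X for alpha, at 27.7% and 40.2%, slightly above ours, on the ground “So each J immediately locks away one G”. The flasks give X in beta at 27.9% and X in alpha at 39.9%.

    G → D (k = 0.0140 /s)
    2 G → E (k = 0.00300 /M/s)
    D → X (k = 0.0280 /s)
    G + J → Z (k = 0.220 /M/s)

In alpha, G + J → Z has half of its turnover behind it by 1.18 s, while the half-life of G by G → D at 0.500 min is 0.83 min, about 42.2 times longer, and Z stands at 20.0% at 2.00 min, against one minus the free share, 20.0%. In beta, Z stands at 48.3% at 2.00 min, against one minus its free share, 48.3%, and X, E, G and D together hold 51.7% of the charge.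

The data stem from a simulated flask with constants of no real substance; the scatter is artificial.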